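The readings are simulated for substances that don't exist; noise was put on by code.

The reading wanted lies at 6.0 h, long after the last reading of the green run at 120 min, so the question is where this flask stops.

| flask | starting material | partner | remark | time |
|---|---|---|---|---|
| green | 0.30 M (in portions, 4) | 1.1 equiv | the very flask that is asked about, followed so far; portions every 1.5 min |  |
| flask | 0.30 M (in portions, 4) | 1.10 equiv | the portions of starting material follow each other after 1.5 min, the first at the start | 6.0 h |

green run (percent of the starting material charged)

| time / min | target / % | side product / % | starting material / % |
|---|---|---|---|
| 8.00 | 39.3 | 16.9 | 45.8 |
| 12.0 | 47.2 | 20.9 | 34.2 |
| 20.0 | 56.8 | 18.9 | 26.1 |
| 30.0 | 59.6 | 20.6 | 21.1 |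
| 50.0 | 63.8 | 21.1 | 14.6 |
| 80.0 | 66.1 | 21.1 | 13.1 |
| 120 | 69.2 | 20.7 | 11.1 |

(readings scatter by 1 percentage point)

- why nothing more happens at 6.0 h, or that something still does (it is still moving / all of the starting material has reacted / the partner has run out first)
- how much target there is at 6.0 h, in percent of the starting material charged
- how much side product there is at 6.0 h, in percent of the starting material charged

- candidate steps: starting material + 2 partner -> side product; starting material + partner -> target
- the reaction counts as stopped when no species that holds the starting material changes by six tenths of a point or more over the second half of the time

Take the target step by itself: one partner per starting material turns the charge into target, with 0.100 of partner to spare as a fraction of the starting material charged. The side step adds a cost of two partner per starting material, so target plus twice side product counts the partner used. At 120 min in the green run that sum reads 111% against a charge of 110%, which is within the scatter, while starting material still reads 11.1%, so partner is the limiting reagent. Side product reads flat from 30.0 min on, with a mean of 20.9%. The balance then gives 68.3% target and leaves 10.8% starting material.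

The last piece is the split, the side product formed per target formed over the run, here 0.306. If each step goes as its equation stands, the side step has one more partner than the target step, so at a given partner level the split should be in proportion to partner. Replacing the falling partner by a straight-line mean gives 0.550 for this flask, counted as a fraction of the starting material charged.

The forecast says the partner has run out first, with 68.5% target and 20.8% side product, because “the partner is nearly gone while about 11% starting material remains”. The reckoning here differs from it slightly, with the values above.

In the flask the partner has run out first, with 69.2% target and 20.4% side product at 6.0 h, and 0.011% of the partner remaining.

    starting material + 2 partner → side product (k = 0.0200 M⁻² s⁻¹)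
    starting material + partner → target (k = 0.00960 M⁻¹ s⁻¹)

At 0.116 h in the flask the target step uses starting material at 3.7 times the rate of the side step, a momentary split of 0.270, which stands beside the 0.306 read from the green run and 0.295 in the flask at 6.0 h.

A neighbour is charged with 4.40 equiv of partner, its other charges as in the flask. Reckoned at two partner for each starting material, its mean partner is near 3.40, so the proportion gives a split of 1.89 and side product of 65.4%. Computed, that neighbour holds 68.6% side product and 31.4% target, with starting material at 0% and partner at 61.7% of its own charge, so there starting material ran out first.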